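**Retrosynthetic overview**

1. 28 ⇐ 24: the last ring, the 3(2H)-furanone, is closed across the ten-membered ring. The ring ynone is hydrated to the 10-hydroxy-1,3-dione, O10 adds to C3, water is lost, and the silyl groups are removed.
2. 24 ⇐ 22: the ten-membered carbocycle and the γ-lactone form in one operation. A CrCl2 allylation makes the C6–C7 bond (the bond made when farnesyl diphosphate cyclises) and the alkoxide lactonises onto C12.
3. 22 ⇐ 21 ⇐ 15 + 19: the (4Z)-3-oxo-6-al unit is stored as a 2-alkynylfuran and released by NBS/H2O. Sonogashira coupling joins the halves and an Appel reaction gives the allyl bromide.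
4. 15 ⇐ 13 (Morita–Baylis–Hillman) ⇐ lactone 7 ⇐ copper–bis(oxazoline) aldol of enolsilane 2 with methyl pyruvate (sets C10), then transfer hydrogenation (sets C8).
5. Ring order: carbocycle, then lactone, then furanone. Starting materials: 1,1-dimethoxypropan-2-one, methyl pyruvate, methyl acrylate, furan-3-ylmethanol.

Assumption: germacrane numbering is used for the ring compounds (C1 ketone, C2=C3 enol ether, C4=C5, C6 lactone carbinol, C8 ester carbinol, C10 quaternary ether carbon, C11=C13 methylene, C12 lactone carbonyl, C14 methyl, C15 hydroxymethyl), the SMILES is read as 4Z,6R,7R,8R,10S, and the ligand enantiomers written in steps 2 and 3 are those expected to give 10S and 8R (the mirror-image ligand is used if the sense proves opposite).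

**Route**

Step 1
Reactants: 1 1,1-dimethoxypropan-2-one
Product: 2 [(3,3-dimethoxyprop-1-en-2-yl)oxy]trimethylsilane
Conditions: LiN(i-Pr)2, THF, −78 °C; Me3SiCl, −78 to 0 °C
Reagents that add atoms: chlorotrimethylsilane, C[Si](C)(C)Cl
Why: Kinetic enolisation at the methyl group (the acetal C–H is hindered) and O-silylation give the enolsilane needed for a Mukaiyama aldol reaction; no stereocentre is formed.

Step 2
Reactants: 2 [(3,3-dimethoxyprop-1-en-2-yl)oxy]trimethylsilane; 3 methyl pyruvate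
Product: 5 methyl (2S)-2-hydroxy-5,5-dimethoxy-2-methyl-4-oxopentanoate, via silyl ether 4 (not isolated)
Conditions: Cu(OTf)2 (10 mol %), (S,S)-t-Bu-box (11 mol %), THF, −78 °C; then 1 M HCl, THF, 0 °C
Reagents that add atoms: none
Why: Evans-type catalytic Mukaiyama aldol addition to pyruvate chelated on divalent copper, in which the bis(oxazoline) ligand leaves the si face of the ketone open and sets the tertiary carbinol (future C10) as S.

Step 3
Reactants: 5 methyl (2S)-2-hydroxy-5,5-dimethoxy-2-methyl-4-oxopentanoate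
Product: 7 (3S,5R)-5-(dimethoxymethyl)-3-hydroxy-3-methyloxolan-2-one, via diol ester 6 (not isolated)
Conditions: RuCl[(R,R)-TsDPEN](p-cymene) (1 mol %), HCO2H/Et3N (5:2), 30 °C; then DBU (0.1 equiv), toluene, 25 °C
Reagents that add atoms: none
Why: Noyori asymmetric transfer hydrogenation reduces the ketone under catalyst control to the 4R alcohol (future C8), and the γ-hydroxy ester then lactonises, which protects O8 and lets C1 be taken cleanly to the aldehyde level.

Step 4
Reactants: 7 (3S,5R)-5-(dimethoxymethyl)-3-hydroxy-3-methyloxolan-2-one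
Product: 9 (2R,4S)-1,1-dimethoxy-4-methylhex-5-yne-2,4-diol, via lactol 8 (not isolated)
Conditions: i-Bu2AlH (2.2 equiv), CH2Cl2, −78 °C; then MeOH, K2CO3, dimethyl (1-diazo-2-oxopropyl)phosphonate, −78 to 25 °C
Reagents that add atoms: dimethyl (1-diazo-2-oxopropyl)phosphonate, CC(=O)C(=[N+]=[N-])P(=O)(OC)OC
Why: Lactone-to-lactol reduction followed in the same flask by Seyferth–Gilbert homologation with the Ohira–Bestmann reagent turns C1 into the terminal alkyne (C1≡C2) and frees O8; C10 is quaternary and cannot epimerise.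

Step 5
Reactants: 9 (2R,4S)-1,1-dimethoxy-4-methylhex-5-yne-2,4-diol
Product: 10 (2R,4S)-4-hydroxy-1,1-dimethoxy-4-methylhex-5-yn-2-yl 2-methylpropanoate
Conditions: i-PrCOCl (1.1 equiv), pyridine, CH2Cl2, 0 °C
Reagents that add atoms: 2-methylpropanoyl chloride, CC(C)C(=O)Cl
Why: Selective acylation of the secondary alcohol (the tertiary propargylic alcohol is too hindered) installs the C8 ester of the target.

Step 6
Reactants: 10 (2R,4S)-4-hydroxy-1,1-dimethoxy-4-methylhex-5-yn-2-yl 2-methylpropanoate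
Product: 13 (2R,4S)-4-methyl-1-oxo-4-(triethylsilyloxy)hex-5-yn-2-yl 2-methylpropanoate, via triethylsilyl ether 11 (not isolated), via lutidinium salt 12 (not isolated)
Conditions: Et3SiOTf (3.5 equiv), 2,6-lutidine (5 equiv), CH2Cl2, −78 to 0 °C; then H2O
Reagents that add atoms: triethylsilyl trifluoromethanesulfonate, CC[Si](CC)(CC)OS(=O)(=O)C(F)(F)F; water, O
Why: Silylation of the tertiary alcohol (which blocks lactol formation with the aldehyde) is followed by Fujioka-type acetal cleavage, in which the silyl triflate and lutidine convert the dimethyl acetal into a lutidinium salt that water hydrolyses, so the C7 aldehyde is unmasked without acid and C8 is untouched.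

Step 7
Reactants: 13 (2R,4S)-4-methyl-1-oxo-4-(triethylsilyloxy)hex-5-yn-2-yl 2-methylpropanoate; 14 methyl acrylate
Product: 15 methyl 2-[(2R,4S)-1-hydroxy-4-methyl-2-(2-methylpropanoyloxy)-4-(triethylsilyloxy)hex-5-yn-1-yl]prop-2-enoate (both C1 epimers)
Conditions: DABCO (1.0 equiv), neat 14 (10 equiv), 25 °C
Reagents that add atoms: none
Why: The Morita–Baylis–Hillman reaction adds the acrylate α-carbon (C11) to the activated α-acyloxy aldehyde and brings in C12 and C13; the C7 carbinol forms as a mixture that is erased in step 11, and short contact with DABCO limits epimerisation at C8.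

Step 8
Reactants: 16 furan-3-ylmethanol
Product: 18 (2-iodofuran-3-yl)methanol, via dilithio species 17 (not isolated)
Conditions: n-BuLi (2.2 equiv), THF, −78 to 0 °C; I2, −78 °C
Reagents that add atoms: iodine, II
Why: Alkoxide-directed ortho-lithiation places lithium at C2 of the furan, and iodination gives the 2,3-disubstituted furan.

Step 9
Reactants: 18 (2-iodofuran-3-yl)methanol
Product: 19 tert-butyl[(2-iodofuran-3-yl)methoxy]diphenylsilane
Conditions: t-BuPh2SiCl, imidazole, DMF, 25 °C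
Reagents that add atoms: tert-butyl(chloro)diphenylsilane, CC(C)(C)[Si](Cl)(c1ccccc1)c1ccccc1
Why: Silyl protection of the future C15 hydroxyl with a group that survives aqueous acetic acid and is removed by fluoride in the last step.

Step 10
Reactants: 15 methyl 2-[(2R,4S)-1-hydroxy-4-methyl-2-(2-methylpropanoyloxy)-4-(triethylsilyloxy)hex-5-yn-1-yl]prop-2-enoate; 19 tert-butyl[(2-iodofuran-3-yl)methoxy]diphenylsilane
Product: 20 methyl 2-[(2R,4S)-6-[3-({[tert-butyl(diphenyl)silyl]oxy}methyl)furan-2-yl]-1-hydroxy-4-methyl-2-(2-methylpropanoyloxy)-4-(triethylsilyloxy)hex-5-yn-1-yl]prop-2-enoate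
Conditions: PdCl2(PPh3)2 (3 mol %), CuI (6 mol %), Et3N, THF, 25 °C
Reagents that add atoms: none
Why: Sonogashira coupling joins furan C2 (future C3) to the alkyne terminus (C2); the allylic alcohol and the esters are inert to zerovalent palladium under these conditions.

Step 11
Reactants: 20 (as above)
Product: 21 methyl (2Z,4R,6S)-2-(bromomethyl)-8-[3-({[tert-butyl(diphenyl)silyl]oxy}methyl)furan-2-yl]-6-methyl-4-(2-methylpropanoyloxy)-6-(triethylsilyloxy)oct-2-en-7-ynoate
Conditions: CBr4, PPh3, CH2Cl2, 0 °C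
Reagents that add atoms: tetrabromomethane, BrC(Br)(Br)Br
Why: Appel bromination with allylic transposition (SN2′) moves bromide to C13 and the double bond to C7=C11 as the more stable Z isomer; both C7 epimers converge, and any secondary bromide gives the same allylchromium later.

Step 12
Reactants: 21 (as above)
Product: 22 methyl (2Z,4R,6S,10Z)-2-(bromomethyl)-10-({[tert-butyl(diphenyl)silyl]oxy}methyl)-6-methyl-4-(2-methylpropanoyloxy)-9,12-dioxo-6-(triethylsilyloxy)dodeca-2,10-dien-7-ynoate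
Conditions: NBS (1.05 equiv), NaHCO3, acetone/H2O (9:1), −20 °C
Reagents that add atoms: water, O
Why: Achmatowicz-type oxidative furan opening (bromonium at furan C5, water at C2, loss of HBr) gives the cis-ene-dicarbonyl compound, so the C4=C5 Z geometry, the C3 ketone and the C6 aldehyde all come from the ring; the product is used at once to avoid Z-to-E isomerisation.

Step 13
Reactants: 22 (as above)
Product: 24 (4Z,6R,7R,8R,10S)-15-(tert-butyldiphenylsilyloxy)-3-oxo-10-(triethylsilyloxy)germacra-4,11(13)-dien-1-yn-12,6-olid-8-yl 2-methylpropanoate, via hydroxy ester 23 (not isolated)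
Conditions: CrCl2 (10 equiv), THF, 25 °C, 22 added over 10 h to 0.002 M; then PPTS (0.2 equiv), CH2Cl2, 25 °C
Reagents that add atoms: none
Why: Intramolecular Nozaki–Hiyama–Kishi allylation, in which the allylchromium from the bromide adds through C7 to the C6 aldehyde (only the aldehyde is attacked; the ynone cannot be reached in a ring) and the alkoxide lactonises onto C12; C7 is set by allylic 1,3-strain from C8 (H8 eclipses the alkene, the aldehyde bonds anti to C9) and C6 by the anti addition mode (H6/H7 trans, trans-fused lactone) expected for an equilibrating allylchromium in a ring-forming transition state.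

Step 14
Reactants: 24 (as above)
Product: 28 (4Z,6R,7R,8R,10S)-15-hydroxy-1-oxo-3,10-epoxygermacra-2,4,11(13)-trien-12,6-olid-8-yl 2-methylpropanoate, via alcohol 25 (not isolated), via dione 26 (not isolated), via silyl furanone 27 (not isolated)
Conditions: Ph3PAuNTf2 (5 mol %), AcOH/THF/H2O (3:1:1), 35 °C; evaporate; HF·pyridine, pyridine, THF, 0 to 25 °C
Reagents that add atoms: water, O
Why: Proposed new method: after acidolysis of the tertiary silyl ether, monovalent gold activates the bent ring alkyne, water adds at C1 (β to the C3 ketone) to give the 10-hydroxy-1,3-dione, O10 adds to the C3 carbonyl (5-exo) and the hemiketal loses water to give the 3(2H)-furanone, with C15–O kept silylated so it cannot add to the alkyne, and fluoride then frees C15–OH; the closest known reaction is the gold-catalysed (or amine/acid-mediated) conversion of open-chain 4-hydroxyalk-2-yn-1-ones into 3(2H)-furanones, and no stereocentre is made or touched.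

**Compound list**

1 | 1,1-dimethoxypropan-2-one | CC(=O)C(OC)OC | starting material
2 | [(3,3-dimethoxyprop-1-en-2-yl)oxy]trimethylsilane | C=C(O[Si](C)(C)C)C(OC)OC | intermediate
3 | methyl pyruvate | CC(=O)C(=O)OC | starting material
4 | methyl (2S)-5,5-dimethoxy-2-methyl-4-oxo-2-(trimethylsilyloxy)pentanoate | COC(=O)[C@@](C)(O[Si](C)(C)C)CC(=O)C(OC)OC | intermediate
5 | methyl (2S)-2-hydroxy-5,5-dimethoxy-2-methyl-4-oxopentanoate | COC(=O)[C@@](C)(O)CC(=O)C(OC)OC | intermediate
6 | methyl (2S,4R)-2,4-dihydroxy-5,5-dimethoxy-2-methylpentanoate | COC(=O)[C@@](C)(O)C[C@@H](O)C(OC)OC | intermediate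
7 | (3S,5R)-5-(dimethoxymethyl)-3-hydroxy-3-methyloxolan-2-one | COC(OC)[C@H]1C[C@](C)(O)C(=O)O1 | intermediate
8 | (3S,5R)-5-(dimethoxymethyl)-3-methyloxolane-2,3-diol (both anomers) | COC(OC)[C@H]1C[C@](C)(O)C(O)O1 | intermediate
9 | (2R,4S)-1,1-dimethoxy-4-methylhex-5-yne-2,4-diol | C#C[C@@](C)(O)C[C@@H](O)C(OC)OC | intermediate
10 | (2R,4S)-4-hydroxy-1,1-dimethoxy-4-methylhex-5-yn-2-yl 2-methylpropanoate | C#C[C@@](C)(O)C[C@@H](OC(=O)C(C)C)C(OC)OC | intermediate
11 | (2R,4S)-1,1-dimethoxy-4-methyl-4-(triethylsilyloxy)hex-5-yn-2-yl 2-methylpropanoate | C#C[C@@](C)(O[Si](CC)(CC)CC)C[C@@H](OC(=O)C(C)C)C(OC)OC | intermediate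
12 | 1-[(2R,4S)-1-methoxy-4-methyl-2-(2-methylpropanoyloxy)-4-(triethylsilyloxy)hex-5-yn-1-yl]-2,6-dimethylpyridin-1-ium trifluoromethanesulfonate (both C1 epimers) | C#C[C@@](C)(O[Si](CC)(CC)CC)C[C@@H](OC(=O)C(C)C)C(OC)[n+]1c(C)cccc1C.[O-]S(=O)(=O)C(F)(F)F | intermediate
13 | (2R,4S)-4-methyl-1-oxo-4-(triethylsilyloxy)hex-5-yn-2-yl 2-methylpropanoate | C#C[C@@](C)(O[Si](CC)(CC)CC)C[C@@H](OC(=O)C(C)C)C=O | intermediate
14 | methyl acrylate | C=CC(=O)OC | starting material
15 | methyl 2-[(2R,4S)-1-hydroxy-4-methyl-2-(2-methylpropanoyloxy)-4-(triethylsilyloxy)hex-5-yn-1-yl]prop-2-enoate (both C1 epimers) | C#C[C@@](C)(O[Si](CC)(CC)CC)C[C@@H](OC(=O)C(C)C)C(O)C(=C)C(=O)OC | intermediate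
16 | furan-3-ylmethanol | OCc1ccoc1 | starting material
17 | lithium (2-lithiofuran-3-yl)methanolate | [Li]OCc1ccoc1[Li] | intermediate
18 | (2-iodofuran-3-yl)methanol | OCc1ccoc1I | intermediate
19 | tert-butyl[(2-iodofuran-3-yl)methoxy]diphenylsilane | CC(C)(C)[Si](OCc1ccoc1I)(c1ccccc1)c1ccccc1 | intermediate
20 | methyl 2-[(2R,4S)-6-[3-({[tert-butyl(diphenyl)silyl]oxy}methyl)furan-2-yl]-1-hydroxy-4-methyl-2-(2-methylpropanoyloxy)-4-(triethylsilyloxy)hex-5-yn-1-yl]prop-2-enoate (both C1 epimers) | CC(C)(C)[Si](OCc1ccoc1C#C[C@@](C)(O[Si](CC)(CC)CC)C[C@@H](OC(=O)C(C)C)C(O)C(=C)C(=O)OC)(c1ccccc1)c1ccccc1 | intermediate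
21 | methyl (2Z,4R,6S)-2-(bromomethyl)-8-[3-({[tert-butyl(diphenyl)silyl]oxy}methyl)furan-2-yl]-6-methyl-4-(2-methylpropanoyloxy)-6-(triethylsilyloxy)oct-2-en-7-ynoate | CC(C)(C)[Si](OCc1ccoc1C#C[C@@](C)(O[Si](CC)(CC)CC)C[C@@H](OC(=O)C(C)C)/C=C(\CBr)C(=O)OC)(c1ccccc1)c1ccccc1 | intermediate
22 | methyl (2Z,4R,6S,10Z)-2-(bromomethyl)-10-({[tert-butyl(diphenyl)silyl]oxy}methyl)-6-methyl-4-(2-methylpropanoyloxy)-9,12-dioxo-6-(triethylsilyloxy)dodeca-2,10-dien-7-ynoate | O=C/C=C(/CO[Si](c1ccccc1)(c1ccccc1)C(C)(C)C)C(=O)C#C[C@@](C)(O[Si](CC)(CC)CC)C[C@@H](OC(=O)C(C)C)/C=C(\CBr)C(=O)OC | intermediate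
23 | methyl (4Z,6R,7S,8R,10S)-15-(tert-butyldiphenylsilyloxy)-6-hydroxy-8-(2-methylpropanoyloxy)-3-oxo-10-(triethylsilyloxy)germacra-4,11(13)-dien-1-yn-12-oate | O[C@@H]1/C=C(/CO[Si](c2ccccc2)(c2ccccc2)C(C)(C)C)C(=O)C#C[C@@](C)(O[Si](CC)(CC)CC)C[C@@H](OC(=O)C(C)C)[C@H]1C(=C)C(=O)OC | intermediate
24 | (4Z,6R,7R,8R,10S)-15-(tert-butyldiphenylsilyloxy)-3-oxo-10-(triethylsilyloxy)germacra-4,11(13)-dien-1-yn-12,6-olid-8-yl 2-methylpropanoate | C=C1C(=O)O[C@@H]2/C=C(/CO[Si](c3ccccc3)(c3ccccc3)C(C)(C)C)C(=O)C#C[C@@](C)(O[Si](CC)(CC)CC)C[C@@H](OC(=O)C(C)C)[C@@H]12 | intermediate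
25 | (4Z,6R,7R,8R,10S)-15-(tert-butyldiphenylsilyloxy)-10-hydroxy-3-oxogermacra-4,11(13)-dien-1-yn-12,6-olid-8-yl 2-methylpropanoate | C=C1C(=O)O[C@@H]2/C=C(/CO[Si](c3ccccc3)(c3ccccc3)C(C)(C)C)C(=O)C#C[C@@](C)(O)C[C@@H](OC(=O)C(C)C)[C@@H]12 | intermediate
26 | (4Z,6R,7R,8R,10S)-15-(tert-butyldiphenylsilyloxy)-10-hydroxy-1,3-dioxogermacra-4,11(13)-dien-12,6-olid-8-yl 2-methylpropanoate | C=C1C(=O)O[C@@H]2/C=C(/CO[Si](c3ccccc3)(c3ccccc3)C(C)(C)C)C(=O)CC(=O)[C@@](C)(O)C[C@@H](OC(=O)C(C)C)[C@@H]12 | intermediate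
27 | (4Z,6R,7R,8R,10S)-15-(tert-butyldiphenylsilyloxy)-1-oxo-3,10-epoxygermacra-2,4,11(13)-trien-12,6-olid-8-yl 2-methylpropanoate | C=C1C(=O)O[C@@H]2/C=C(/CO[Si](c4ccccc4)(c4ccccc4)C(C)(C)C)C3=CC(=O)[C@](C)(C[C@@H](OC(=O)C(C)C)[C@@H]12)O3 | intermediate
28 | (4Z,6R,7R,8R,10S)-15-hydroxy-1-oxo-3,10-epoxygermacra-2,4,11(13)-trien-12,6-olid-8-yl 2-methylpropanoate | C=C1C(=O)O[C@@H]2/C=C(/CO)C3=CC(=O)[C@](C)(C[C@@H](OC(=O)C(C)C)[C@@H]12)O3 | target

**Step count and weak points**

Total steps: 14. Longest linear sequence: 12 (steps 1–7 and 10–14).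

The three steps most likely to fail:

Step 13 (chromium macrocyclisation). The risks are the strain of the cyclodecenynone, reduction of the ene-dicarbonyl unit by divalent chromium, and the C6/C7 configuration. The fallback sets out from 22 and changes the order of ring formation. The gold-catalysed hydration/cyclisation of step 14 (Ph3PAuNTf2, AcOH/THF/H2O) is run first on the open chain to give the furanone methyl (2Z,4R)-2-(bromomethyl)-5-[(2S)-5-{(2Z)-1-[(tert-butyldiphenylsilyl)oxy]-4-oxobut-2-en-2-yl}-2-methyl-3-oxo-2,3-dihydrofuran-2-yl]-4-(2-methylpropanoyloxy)pent-2-enoate F1. Its ketone is now a vinylogous ester and no longer easily reduced. F1 is then cyclised with CrCl2 in THF at high dilution, with lactonisation, and comes back to the route at 27, which only needs the fluoride stage of step 14.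

Step 14 (gold-catalysed hydration across the ring). The alkyne may not hydrate cleanly inside the strained ring, and the methylene lactone is sensitive. The fallback sets out from 24 and uses the classical amine route with the methylene lactone masked. Excess Et2NH in THF adds to the ynone and to the exocyclic methylene to give the bis-adduct (4Z)-1,13-bis(diethylamino)-15-(tert-butyldiphenylsilyloxy)-3-oxo-10-(triethylsilyloxy)germacra-1,4-dien-12,6-olid-8-yl 2-methylpropanoate F2. Aqueous AcOH hydrolyses the enaminone, removes the triethylsilyl group and closes the furanone, giving the amino lactone 13-(diethylamino)-11,13-dihydro-27 F3. MeI and then NaHCO3 (Hofmann elimination) restore the methylene lactone, and the route is rejoined at 27.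

Step 7 (Morita–Baylis–Hillman reaction on an α-acyloxy aldehyde). The risks are epimerisation at C8 and acyl migration to the new C7 hydroxyl. The fallback sets out from 13 and builds the acrylate by olefination. A Horner–Wadsworth–Emmons reaction (LiCl, i-Pr2NEt, MeCN, 0 °C) uses the phosphonate methyl 2-(dimethoxyphosphoryl)-3-hydroxypropanoate F4, made from trimethyl phosphonoacetate and formaldehyde. It gives the primary allylic alcohol methyl (2E,4R,6S)-2-(hydroxymethyl)-6-methyl-4-(2-methylpropanoyloxy)-6-(triethylsilyloxy)oct-2-en-7-ynoate F5, which has no secondary hydroxyl next to the ester. Sonogashira coupling with 19 under the conditions of step 10 gives methyl (2E,4R,6S)-8-[3-({[tert-butyl(diphenyl)silyl]oxy}methyl)furan-2-yl]-2-(hydroxymethyl)-6-methyl-4-(2-methylpropanoyloxy)-6-(triethylsilyloxy)oct-2-en-7-ynoate F6. Appel bromination (CBr4, PPh3) then comes back to the route at 21.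

**Further compounds**

F1 | step 13 | methyl (2Z,4R)-2-(bromomethyl)-5-[(2S)-5-{(2Z)-1-[(tert-butyldiphenylsilyl)oxy]-4-oxobut-2-en-2-yl}-2-methyl-3-oxo-2,3-dihydrofuran-2-yl]-4-(2-methylpropanoyloxy)pent-2-enoate | O=C/C=C(/CO[Si](c1ccccc1)(c1ccccc1)C(C)(C)C)C1=CC(=O)[C@](C)(C[C@@H](OC(=O)C(C)C)/C=C(\CBr)C(=O)OC)O1
F2 | step 14 | (4Z)-1,13-bis(diethylamino)-15-(tert-butyldiphenylsilyloxy)-3-oxo-10-(triethylsilyloxy)germacra-1,4-dien-12,6-olid-8-yl 2-methylpropanoate (C11 epimers) | CCN(CC)CC1C(=O)O[C@@H]2/C=C(/CO[Si](c3ccccc3)(c3ccccc3)C(C)(C)C)C(=O)C=C(N(CC)CC)[C@@](C)(O[Si](CC)(CC)CC)C[C@@H](OC(=O)C(C)C)[C@@H]12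
F3 | step 14 | 13-(diethylamino)-11,13-dihydro derivative of 27 (C11 epimers) | CCN(CC)CC1C(=O)O[C@@H]2/C=C(/CO[Si](c4ccccc4)(c4ccccc4)C(C)(C)C)C3=CC(=O)[C@](C)(C[C@@H](OC(=O)C(C)C)[C@@H]12)O3
F4 | step 7 | methyl 2-(dimethoxyphosphoryl)-3-hydroxypropanoate | COC(=O)C(CO)P(=O)(OC)OC
F5 | step 7 | methyl (2E,4R,6S)-2-(hydroxymethyl)-6-methyl-4-(2-methylpropanoyloxy)-6-(triethylsilyloxy)oct-2-en-7-ynoate | C#C[C@@](C)(O[Si](CC)(CC)CC)C[C@@H](OC(=O)C(C)C)/C=C(\CO)C(=O)OC
F6 | step 7 | methyl (2E,4R,6S)-8-[3-({[tert-butyl(diphenyl)silyl]oxy}methyl)furan-2-yl]-2-(hydroxymethyl)-6-methyl-4-(2-methylpropanoyloxy)-6-(triethylsilyloxy)oct-2-en-7-ynoate | CC(C)(C)[Si](OCc1ccoc1C#C[C@@](C)(O[Si](CC)(CC)CC)C[C@@H](OC(=O)C(C)C)/C=C(\CO)C(=O)OC)(c1ccccc1)c1ccccc1
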